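## The problem

The target is a C40 carotenoid in which one end of lycopene is closed to a cyclopentane (carotenoid numbering, ring carbons C2, C3, C4, C5, C6). The ring carries an isopropenyl group (C1 with C16 and C17) on C2, a tertiary methyl carbinol at C5, and on C6 a chain of ten conjugated E double bonds (C7 to C5′) that ends in the isolated C1′=C2′ alkene. The three ring stereocentres are contiguous: C2 (S), C5 (S) and C6 (R). The chain on C6 is trans to the isopropenyl group and cis to the C5 hydroxyl. C5 is quaternary and cannot be corrected later, so C5 and C6 must be set as a pair. C2 and C6 each sit α to a carbonyl at some stage and can fall back to the trans arrangement. The polyene will not tolerate acid, light or oxygen. The C5 hydroxyl is β to C7, which invites retro-aldol cleavage or elimination when C7 is an aldehyde and ether formation when an allylic cation is raised in the chain. The chain itself follows the C15 + C10 + C15 Wittig logic, so the real problem is a C10 cyclopentane aldehyde with three stereocentres. The enabling feature is that C1 is an acetyl carbon in disguise. Taken into the ring, it turns the cyclopentane into a cyclohexane C1–C2–C6–C5–C4–C3 with a 1,4 pair of methyl carbinols, which a Diels–Alder reaction can build. A 1,2-shift of C3 from C1 to C2 then returns the five-membered ring, expels C1 as acetyl and sets C2 by inversion.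

## Retrosynthesis

**Silyl ether and C11=C12.** Target 34 is taken back to its triethylsilyl ether 33, so that the C5 oxygen stays masked through every operation on C7 and C11 and is freed at the end by fluoride, without acid. The C11=C12 bond of 33 is cut (Wittig) into the ring C15 phosphonium salt 27 and the C25 aldehyde 32. A cut at C7=C8 would pair a hindered, epimerisable ring aldehyde with a C30 ylide. A cut at C9=C10 or C13=C14 would form a trisubstituted double bond with poor control. C11=C12 is disubstituted, can be equilibrated to E, and is the most convergent cut. Salt 27 holds all three stereocentres on fifteen carbons and 32 is achiral. The coupling must tolerate the silyl ether and the isopropenyl group.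

**The ψ half.** Aldehyde 32 is cut at C11′=C12′ into the ψ-end phosphonium salt 30 and the C10 dialdehyde 31, used in excess so that one formyl group reacts. Salt 30 goes back through the tertiary allylic alcohol 29 to pseudoionone 28. The C10′–C11′ unit is a vinyl group added to the ketone, and the salt forms with allylic transposition. Nothing stereogenic is involved and these three steps lie off the longest sequence.

**C7=C8.** Salt 27 comes from allylic alcohol 25, and 25 from dienoate 24. Ester 24 is cut at C7=C8 (Horner–Wadsworth–Emmons) into the C10 ring aldehyde 22 and the C5 phosphonate 23. The neighbouring cut at C9=C10 would need an olefination of a methyl ketone and gives a less reliable trisubstituted alkene; 23 brings that bond in ready-made. The olefination must be E-selective and must leave C6 alone, which is α to the aldehyde and β to the silyloxy group.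

**Ring appendages.** Aldehyde 22 is simplified through alcohol 21 to the p-methoxybenzyl ether 20, and the isopropenyl group of 20 to the acetyl group of 19 (C1=C16 cut, Wittig methylenation). Methylenation comes first, while C7 is still an ether, so only one carbonyl is present. The ether is then removed oxidatively so that neither the silyl ether nor the alkene meets acid.

**The key cut, C2–C3.** In 19 the bond C2–C3 is broken and C3 is reattached to C1. The precursor is cyclohexane 18, in which C1 is a ring carbon bearing methyl and hydroxyl, and C2 bears a mesylate cis to that hydroxyl and trans to the C6 arm. The alternatives are cuts at C2–C6, C5–C6 or C1–C2 on an open chain or on a cyclopentenone. This cut instead exchanges three adjacent stereocentres on a five-membered ring for a cyclohexane whose substituents can be placed by cycloaddition and alkene addition, and it sets C2 by a stereospecific inversion. The shift needs the C2–O bond anti-periplanar to C1–C3, which means an equatorial mesylate in the chair that keeps the arm equatorial.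

**cis-Diol monomesylate.** Mesylate 18 comes from diol 17, and the two C–O bonds of 17 are cut together back to cyclohexene 16. Osmylation must occur on the face opposite the C6 arm. The arm and the C5 silyloxy group are on the same face, so both steer the reagent the same way. Of the two hydroxyls only the secondary one is sulfonylated.

**The C5 methyl carbinol.** Silyl ether 16 goes back to tertiary alcohol 15. Its C18 methyl is traced through epoxide 14 and tosylate 13 to the primary hydroxyl of diol 12, and the diol to the spiro lactone acetal 11. C5 therefore stays a stereocentre from the cycloaddition onward. A ketone at C5 (from a 2-haloacrolein-type ketene equivalent, followed by methyl addition) was rejected for two reasons. It would leave C6 as the only stereocentre, α to a carbonyl and allylic at once, and so prone to racemisation. It would also turn any exo/endo mixture into loss of enantiopurity.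

**Diels–Alder.** Adduct 11 is cut at C5–C6 and C3–C4 into diene 5 and the lactic acid-derived methylene dioxolanone 10. The 1-alkyl and 3-methyl groups of the diene both direct the dienophile's substituted carbon to C6 (ortho/para). The s-cis-locked dienophile reacts with open-chain dienes through the carbonyl-exo transition state, which puts the ring oxygen cis to the C6 arm, exactly the C5/C6 relation of the target. The tert-butyl group shields one face, so absolute configuration comes from lactic acid.

**Building blocks.** Diene 5 is the p-methoxybenzyl ether of dienol 4, made from ester 3, the Horner–Wadsworth–Emmons product of methacrolein 1 and phosphonoacetate 2. Dienophile 10 comes from dioxolanone 8 through bromide 9, and 8 from (R)-lactic acid 6 and pivalaldehyde 7.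

## Roads not taken

**Alternative 1:** Three-component coupling on a ready-made ring. The cut removes C1–C2 and C6–C7 from cyclopent-2-en-1-one A1. In the forward sense, a copper-catalysed asymmetric conjugate addition of an isopropenylmagnesium halide forms C1–C2. The enolate is held as its silyl enol ether and then alkylated at C6 by an orthoformate under a boron Lewis acid, giving (2S,3S)-2-(dimethoxymethyl)-3-(prop-1-en-2-yl)cyclopentan-1-one A2.
- Merits: the ring is bought, the isopropenyl group and C7 arrive in their final oxidation states, and the C2/C6 trans relation follows from anti trapping of the enolate. A2 is reached in one or two operations, against thirteen steps to 19 here.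
- Weak points: cyclopentenone is the least tractable enone for this asymmetric addition, and an alkenyl nucleophile more so. C5 must then come from methyl addition to the ketone of A2. Its α-carbon C6 is epimerisable and can lose methoxide, and its faces are distinguished only by the C6 acetal (which steers correctly) against the C2 isopropenyl group on the other face.
- Comparison: this road is clearly shorter. The chosen plan offers in return a C5 centre set together with C6 in a cycloaddition, and a C2 centre set by inversion, not by the enantioselectivity of one catalytic step.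

**Alternative 2:** Aldol-lactonisation of a chiral-pool keto acid. The cut is C5–C6, with a temporary O–C7 bond. (S)-Limonene A3 is cleaved at its ring alkene to (3S)-6-oxo-3-(prop-1-en-2-yl)heptanoic acid A4. Carboxyl activation with a nucleophilic amine gives an ammonium enolate whose C6 adds to the methyl ketone carbon C5. The tertiary alkoxide then closes the cis-fused β-lactone (1R,2S,5S)-5-methyl-2-(prop-1-en-2-yl)-6-oxabicyclo[3.2.0]heptan-7-one A5.
- Merits: C2 comes from the chiral pool. The four-membered ring forces the C5 oxygen and C7 to be cis, which is the relation the target needs. No protecting group is used up to that point and the sequence is short.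
- Weak points: C5 and C6 are set relative to C2 by 1,3-induction in the aldol transition state. The ring alkene of A3 must be cleaved in the presence of the isopropenyl group. Opening A5 to the C7 aldehyde passes through a free β-hydroxy carbonyl compound that is prone to retro-aldol cleavage.
- Comparison: in step count and in the way it delivers the C5/C6 relation, this road is at least as good as the chosen one. The chosen plan sets against it a C2 centre fixed by a stereospecific shift (and thermodynamically trans), C5/C6 fixed by auxiliary-controlled cycloaddition, and equal access to either enantiomer from lactic acid.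

**Alternative 3:** Anodic cyclisation of an open chain. The cut is C2–C6. The precursor is tert-butyl{[(3S,1E,6E)-1-methoxy-3,7-dimethyl-8-(trimethylsilyl)octa-1,6-dien-3-yl]oxy}dimethylsilane A6. Constant-current oxidation in methanol turns its enol ether into a radical cation. The allylsilane carbon C2 attacks C6 (5-exo), C7 is trapped as the dimethyl acetal and loss of silicon leaves the isopropenyl group, giving tert-butyl{[(1S,2R,3S)-2-(dimethoxymethyl)-1-methyl-3-(prop-1-en-2-yl)cyclopentyl]oxy}dimethylsilane A7.
- Merits: the ring, the C7 acetal and the isopropenyl group appear in one step, and the single pre-existing stereocentre C5 is a tertiary carbinol of a kind the terpene pool supplies.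
- Weak points: two new stereocentres (C2, C6) must be set against a quaternary C5 in a flexible radical-cation transition state. Nothing enforces the C5/C6 cis relation. A6 needs several steps to carry both the enol ether and the allylsilane, and electrolysis equipment is required.
- Comparison: the length is comparable to the chosen plan and the oxidation-state economy is better. The stereochemical outcome is less predictable than the cycloaddition plus stereospecific shift used here.

Key step: step 13

Assumption: pseudoionone 28 is used as its (3E,5E) isomer (any 5Z material is removed when phosphonium salt 30 is crystallised), and (R)-lactic acid 6 is used enantiopure.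

## Route

Step 1
Reactants: 1 methacrolein; 2 triethyl phosphonoacetate
Product: 3 ethyl (2E)-4-methylpenta-2,4-dienoate
Conditions: NaH, THF, 0 °C to rt
Reagents that add atoms: none
Why: Horner–Wadsworth–Emmons olefination of an enal with a stabilised phosphonate anion; 1,2-addition is favoured and the new disubstituted double bond should form E.

Step 2
Reactants: 3 ethyl (2E)-4-methylpenta-2,4-dienoate
Product: 4 (2E)-4-methylpenta-2,4-dien-1-ol
Conditions: i-Bu2AlH (2.2 equiv), CH2Cl2, −78 to 0 °C
Reagents that add atoms: none
Why: 1,2-reduction of an α,β-unsaturated ester to the allylic alcohol by an aluminium hydride; the diene is not touched.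

Step 3
Reactants: 4 (2E)-4-methylpenta-2,4-dien-1-ol
Product: 5 1-methoxy-4-({[(2E)-4-methylpenta-2,4-dien-1-yl]oxy}methyl)benzene
Conditions: NaH, 4-methoxybenzyl chloride, n-Bu4NI (cat.), THF–DMF, 0 °C to rt
Reagents that add atoms: 4-methoxybenzyl chloride, COc1ccc(CCl)cc1
Why: Williamson etherification; the p-methoxybenzyl ether survives hydrides, alkoxide and ylides and is later removed oxidatively without acid.

Step 4
Reactants: 6 (R)-lactic acid; 7 pivalaldehyde
Product: 8 (2R,5R)-2-tert-butyl-5-methyl-1,3-dioxolan-4-one
Conditions: TsOH·H2O (cat.), pentane, reflux with water separator; recrystallisation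
Reagents that add atoms: none
Why: Acid-catalysed acetalisation of an α-hydroxy acid; the cis isomer is favoured and is purified by crystallisation, so the acetal carbon takes its configuration from lactic acid.

Step 5
Reactants: 8 (2R,5R)-2-tert-butyl-5-methyl-1,3-dioxolan-4-one
Product: 10 (2R)-2-tert-butyl-5-methylidene-1,3-dioxolan-4-one, via 5-bromo dioxolanone 9 (not isolated)
Conditions: N-bromosuccinimide, AIBN (cat.), PhCF3, reflux; then Et3N, 0 °C to rt
Reagents that add atoms: none
Why: Wohl–Ziegler radical bromination at the captodative C5–H, then base-induced dehydrobromination; the lactic acid centre is lost but the acetal centre set from it remains.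

Step 6
Reactants: 5 1-methoxy-4-({[(2E)-4-methylpenta-2,4-dien-1-yl]oxy}methyl)benzene; 10 (2R)-2-tert-butyl-5-methylidene-1,3-dioxolan-4-one
Product: 11 (2R,5S,6S)-2-tert-butyl-6-{[(4-methoxyphenyl)methoxy]methyl}-8-methyl-1,3-dioxaspiro[4.5]dec-7-en-4-one
Conditions: toluene, BHT (cat.), 80 °C, sealed tube
Reagents that add atoms: none
Why: Thermal Diels–Alder reaction; the 1-alkyl and 3-methyl groups of the diene both direct the spiro carbon to C6 (ortho/para), the carbonyl-exo transition state expected for this s-cis-locked α-oxyacrylate with open-chain dienes puts the ring oxygen cis to the C6 arm, and addition anti to the tert-butyl group fixes the absolute configuration of C5 and C6.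

Step 7
Reactants: 11 (2R,5S,6S)-2-tert-butyl-6-{[(4-methoxyphenyl)methoxy]methyl}-8-methyl-1,3-dioxaspiro[4.5]dec-7-en-4-one
Product: 12 (1S,2S)-1-(hydroxymethyl)-2-{[(4-methoxyphenyl)methoxy]methyl}-4-methylcyclohex-3-en-1-ol
Conditions: LiAlH4, THF, 0 °C to rt
Reagents that add atoms: none
Why: Hydride reduction of the lactone carbonyl frees the C18 primary alcohol, and collapse of the hemiacetal frees the tertiary C5 hydroxyl; no bond to C5 or C6 is broken.

Step 8
Reactants: 12 (1S,2S)-1-(hydroxymethyl)-2-{[(4-methoxyphenyl)methoxy]methyl}-4-methylcyclohex-3-en-1-ol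
Product: 13 [(1S,2S)-1-hydroxy-2-{[(4-methoxyphenyl)methoxy]methyl}-4-methylcyclohex-3-en-1-yl]methyl 4-methylbenzenesulfonate
Conditions: TsCl, pyridine, CH2Cl2, 0 °C
Reagents that add atoms: 4-methylbenzenesulfonyl chloride, Cc1ccc(cc1)S(Cl)(=O)=O
Why: Selective sulfonylation of a primary hydroxyl beside a tertiary one, resting on the large rate difference.

Step 9
Reactants: 13 [(1S,2S)-1-hydroxy-2-{[(4-methoxyphenyl)methoxy]methyl}-4-methylcyclohex-3-en-1-yl]methyl 4-methylbenzenesulfonate
Product: 15 (1S,2S)-2-{[(4-methoxyphenyl)methoxy]methyl}-1,4-dimethylcyclohex-3-en-1-ol, via spiro-epoxide 14 (not isolated)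
Conditions: LiBHEt3 (3 equiv), THF, 0 °C to rt; then H2O
Reagents that add atoms: none
Why: The hydride deprotonates the tertiary hydroxyl, the alkoxide closes the epoxide by displacing tosylate at the primary carbon, and hydride opens the epoxide at its CH2 terminus (SN2), so C18 becomes the methyl group and C5 keeps its configuration.

Step 10
Reactants: 15 (1S,2S)-2-{[(4-methoxyphenyl)methoxy]methyl}-1,4-dimethylcyclohex-3-en-1-ol
Product: 16 triethyl{[(1S,2S)-2-{[(4-methoxyphenyl)methoxy]methyl}-1,4-dimethylcyclohex-3-en-1-yl]oxy}silane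
Conditions: Et3SiOTf, 2,6-lutidine, CH2Cl2, −78 to 0 °C
Reagents that add atoms: triethylsilyl trifluoromethanesulfonate, CC[Si](CC)(CC)OS(=O)(=O)C(F)(F)F
Why: Silylation of a hindered tertiary alcohol with a silyl triflate; the ether later blocks retro-aldol cleavage and elimination and adds bulk to the ring face that carries the C6 arm.

Step 11
Reactants: 16 triethyl{[(1S,2S)-2-{[(4-methoxyphenyl)methoxy]methyl}-1,4-dimethylcyclohex-3-en-1-yl]oxy}silane
Product: 17 (1S,2R,3R,4S)-3-{[(4-methoxyphenyl)methoxy]methyl}-1,4-dimethyl-4-[(triethylsilyl)oxy]cyclohexane-1,2-diol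
Conditions: OsO4 (2 mol %), 4-methylmorpholine N-oxide, acetone–H2O, rt
Reagents that add atoms: osmium tetroxide (catalytic oxygen carrier), O=[Os](=O)(=O)=O; 4-methylmorpholine N-oxide, C[N+]1([O-])CCOCC1; water, O
Why: Catalytic osmylation (suprafacial cis-dihydroxylation); the reagent should approach the trisubstituted alkene from the face opposite the allylic C6 arm and the C5 silyloxy group, so both new hydroxyls (C1 and C2) end up trans to the arm.

Step 12
Reactants: 17 (1S,2R,3R,4S)-3-{[(4-methoxyphenyl)methoxy]methyl}-1,4-dimethyl-4-[(triethylsilyl)oxy]cyclohexane-1,2-diol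
Product: 18 (1R,2S,5S,6R)-2-hydroxy-6-{[(4-methoxyphenyl)methoxy]methyl}-2,5-dimethyl-5-[(triethylsilyl)oxy]cyclohexyl methanesulfonate
Conditions: MsCl, Et3N, CH2Cl2, −20 to 0 °C
Reagents that add atoms: methanesulfonyl chloride, CS(Cl)(=O)=O
Why: Selective sulfonylation of the secondary hydroxyl of a secondary/tertiary diol; the amine base does not form the tertiary alkoxide, so no rearrangement occurs at this stage.

Step 13
Reactants: 18 (1R,2S,5S,6R)-2-hydroxy-6-{[(4-methoxyphenyl)methoxy]methyl}-2,5-dimethyl-5-[(triethylsilyl)oxy]cyclohexyl methanesulfonate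
Product: 19 1-[(1S,2S,3S)-2-{[(4-methoxyphenyl)methoxy]methyl}-3-methyl-3-[(triethylsilyl)oxy]cyclopentyl]ethan-1-one
Conditions: KOt-Bu (1.2 equiv), t-BuOH–THF, 0 °C to rt
Reagents that add atoms: none
Why: KOt-Bu deprotonates the tertiary C1 hydroxyl; in the chair that keeps the C6 arm, both methyl groups and the C2 mesylate equatorial, the C1–C3 ring bond is anti-periplanar to the C2–O bond, and the alkoxide drives C3 from C1 to C2 with loss of mesylate while C1 becomes the acetyl carbonyl. The closest known reaction type is the semipinacol (pinacol-type) ring contraction of 1-alkylcyclohexane-cis-1,2-diol 2-sulfonates to acylcyclopentanes. No new ring is closed: the six-membered ring contracts to the five-membered ring by a suprafacial 1,2-alkyl shift that forms C2–C3. The new stereocentre C2 is set by inversion at the mesylate carbon, so its configuration (acetyl trans to the C6 arm) follows from the diol configuration laid down in step 11, and C5 and C6 are untouched. The step needs ring-bond migration to win over methyl migration, epoxide closure and elimination: the cis relation of the two oxygens rules out backside epoxide closure, the equatorial mesylate has neither a hydrogen nor the methyl group anti-periplanar to it, and the alternative chair would carry four axial groups. C2–H of the product is α to the ketone, but the trans isomer formed is also the more stable one, so alkoxide cannot erode it; low temperature and short reaction time limit aldol self-condensation.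

Step 14
Reactants: 19 1-[(1S,2S,3S)-2-{[(4-methoxyphenyl)methoxy]methyl}-3-methyl-3-[(triethylsilyl)oxy]cyclopentyl]ethan-1-one
Product: 20 triethyl{[(1S,2S,3S)-2-{[(4-methoxyphenyl)methoxy]methyl}-1-methyl-3-(prop-1-en-2-yl)cyclopentyl]oxy}silane
Conditions: Ph3PCH3Br, KOt-Bu, THF, 0 °C; then 19, 0 °C to rt
Reagents that add atoms: methyltriphenylphosphonium bromide (source of the methylene carbon), C[P+](c1ccccc1)(c1ccccc1)c1ccccc1.[Br-]
Why: Wittig methylenation of a methyl ketone with a salt-free ylide; any epimerisation at C2 by the basic ylide leads back to the same, more stable trans isomer.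

Step 15
Reactants: 20 triethyl{[(1S,2S,3S)-2-{[(4-methoxyphenyl)methoxy]methyl}-1-methyl-3-(prop-1-en-2-yl)cyclopentyl]oxy}silane
Product: 21 [(1S,2S,5S)-2-methyl-5-(prop-1-en-2-yl)-2-[(triethylsilyl)oxy]cyclopentyl]methanol
Conditions: DDQ, CH2Cl2–pH 7 buffer, 0 °C to rt
Reagents that add atoms: none
Why: Oxidative cleavage of the electron-rich benzyl ether (hydride abstraction, hydrolysis of the oxocarbenium ion) under buffered conditions; the silyl ether and the 1,1-disubstituted alkene are left alone.

Step 16
Reactants: 21 [(1S,2S,5S)-2-methyl-5-(prop-1-en-2-yl)-2-[(triethylsilyl)oxy]cyclopentyl]methanol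
Product: 22 (1R,2S,5S)-2-methyl-5-(prop-1-en-2-yl)-2-[(triethylsilyl)oxy]cyclopentane-1-carbaldehyde
Conditions: Dess–Martin periodinane, pyridine, CH2Cl2, 0 °C to rt
Reagents that add atoms: none
Why: Dess–Martin oxidation under buffered, non-basic conditions gives the aldehyde without epimerising C6 or eliminating the β-silyloxy group.

Step 17
Reactants: 22 (1R,2S,5S)-2-methyl-5-(prop-1-en-2-yl)-2-[(triethylsilyl)oxy]cyclopentane-1-carbaldehyde; 23 ethyl (2E)-4-(diethoxyphosphoryl)-3-methylbut-2-enoate
Product: 24 ethyl (2E,4E)-3-methyl-5-[(1R,2S,5S)-2-methyl-5-(prop-1-en-2-yl)-2-[(triethylsilyl)oxy]cyclopentyl]penta-2,4-dienoate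
Conditions: 23, LiN(SiMe3)2, THF, −78 °C; then 22, −78 to 0 °C
Reagents that add atoms: none
Why: Vinylogous Horner–Wadsworth–Emmons olefination; the stabilised anion should add to the aldehyde faster than it deprotonates it, the new C7=C8 bond should form E, and the C9=C10 geometry is carried in from 23 (any 9Z isomer is removed by chromatography).

Step 18
Reactants: 24 ethyl (2E,4E)-3-methyl-5-[(1R,2S,5S)-2-methyl-5-(prop-1-en-2-yl)-2-[(triethylsilyl)oxy]cyclopentyl]penta-2,4-dienoate
Product: 25 (2E,4E)-3-methyl-5-[(1R,2S,5S)-2-methyl-5-(prop-1-en-2-yl)-2-[(triethylsilyl)oxy]cyclopentyl]penta-2,4-dien-1-ol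
Conditions: i-Bu2AlH (2.2 equiv), CH2Cl2, −78 °C
Reagents that add atoms: none
Why: 1,2-reduction of the dienoate to the allylic alcohol; the silyl ether is inert to the aluminium hydride.

Step 19
Reactants: 25 (2E,4E)-3-methyl-5-[(1R,2S,5S)-2-methyl-5-(prop-1-en-2-yl)-2-[(triethylsilyl)oxy]cyclopentyl]penta-2,4-dien-1-ol
Product: 27 triphenyl{(2E,4E)-3-methyl-5-[(1R,2S,5S)-2-methyl-5-(prop-1-en-2-yl)-2-[(triethylsilyl)oxy]cyclopentyl]penta-2,4-dien-1-yl}phosphonium bromide, via allylic bromide 26 (not isolated)
Conditions: CBr4, PPh3 (1.1 equiv), CH2Cl2, −20 to 0 °C; then PPh3 (1.3 equiv), rt, dark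
Reagents that add atoms: triphenylphosphine, c1ccc(cc1)P(c1ccccc1)c1ccccc1; carbon tetrabromide, BrC(Br)(Br)Br
Why: Appel bromination under neutral conditions, then SN2 quaternisation of triphenylphosphine by the primary allylic bromide; no acid is present, so neither the silyl ether nor the dienyl system is ionised.

Step 20
Reactants: 28 pseudoionone, (3E,5E)-6,10-dimethylundeca-3,5,9-trien-2-one
Product: 29 (4E,6E)-3,7,11-trimethyldodeca-1,4,6,10-tetraen-3-ol (racemic at C3)
Conditions: CH2=CHMgBr, THF, −20 to 0 °C; aq. NH4Cl
Reagents that add atoms: vinylmagnesium bromide, C=C[Mg]Br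
Why: 1,2-addition of a vinyl Grignard reagent to the unhindered methyl ketone of the dienone; the new stereocentre is removed in the next step.

Step 21
Reactants: 29 (4E,6E)-3,7,11-trimethyldodeca-1,4,6,10-tetraen-3-ol
Product: 30 triphenyl[(2E,4E,6E)-3,7,11-trimethyldodeca-2,4,6,10-tetraen-1-yl]phosphonium bromide
Conditions: PPh3·HBr, MeOH, 0 °C to rt; crystallisation
Reagents that add atoms: triphenylphosphine hydrobromide, [PH+](c1ccccc1)(c1ccccc1)c1ccccc1.[Br-]
Why: Acid-mediated allylic transposition: the tertiary bis-allylic alcohol ionises and the delocalised cation is captured by triphenylphosphine at its primary terminus, giving the conjugated salt, whose E isomer is purified by crystallisation.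

Step 22
Reactants: 30 triphenyl[(2E,4E,6E)-3,7,11-trimethyldodeca-2,4,6,10-tetraen-1-yl]phosphonium bromide; 31 (2E,4E,6E)-2,7-dimethylocta-2,4,6-trienedial
Product: 32 (2E,4E,6E,8E,10E,12E,14E)-2,7,11,15,19-pentamethylicosa-2,4,6,8,10,12,14,18-octaenal
Conditions: 31 (3 equiv), NaOMe, MeOH–CH2Cl2, 0 °C to rt; then reflux in n-heptane, dark
Reagents that add atoms: none
Why: Wittig reaction of the allylic ylide with one formyl group of the dialdehyde used in excess; the new disubstituted C11′=C12′ bond is equilibrated to E by heating.

Step 23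
Reactants: 27 triphenyl{(2E,4E)-3-methyl-5-[(1R,2S,5S)-2-methyl-5-(prop-1-en-2-yl)-2-[(triethylsilyl)oxy]cyclopentyl]penta-2,4-dien-1-yl}phosphonium bromide; 32 (2E,4E,6E,8E,10E,12E,14E)-2,7,11,15,19-pentamethylicosa-2,4,6,8,10,12,14,18-octaenal
Product: 33 triethyl({(1S,2R,3S)-1-methyl-2-[(1E,3E,5E,7E,9E,11E,13E,15E,17E,19E)-3,7,12,16,20,24-hexamethylpentacosa-1,3,5,7,9,11,13,15,17,19,23-undecaen-1-yl]-3-(prop-1-en-2-yl)cyclopentyl}oxy)silane
Conditions: NaOMe, MeOH–CH2Cl2, 0 °C to rt, dark, argon; then reflux in n-heptane
Reagents that add atoms: none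
Why: Wittig coupling of the ring C15 ylide with the C25 polyenal forms C11=C12; the disubstituted bond is brought to E by thermal equilibration, and the mild alkoxide leaves the tertiary silyl ether in place.

Step 24
Reactants: 33 triethyl({(1S,2R,3S)-1-methyl-2-[(1E,3E,5E,7E,9E,11E,13E,15E,17E,19E)-3,7,12,16,20,24-hexamethylpentacosa-1,3,5,7,9,11,13,15,17,19,23-undecaen-1-yl]-3-(prop-1-en-2-yl)cyclopentyl}oxy)silane
Product: 34 (1S,2R,3S)-1-methyl-2-[(1E,3E,5E,7E,9E,11E,13E,15E,17E,19E)-3,7,12,16,20,24-hexamethylpentacosa-1,3,5,7,9,11,13,15,17,19,23-undecaen-1-yl]-3-(prop-1-en-2-yl)cyclopentan-1-ol (CNP0222499.1)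
Conditions: n-Bu4NF, THF, 0 °C to rt, dark, argon
Reagents that add atoms: none
Why: Fluoride-induced cleavage of the Si–O bond; the conditions are non-acidic, so the tertiary alcohol neither ionises nor dehydrates and the polyene is not isomerised.

## Compound list

1 | methacrolein (2-methylprop-2-enal) | C=C(C)C=O | starting material
2 | triethyl phosphonoacetate | CCOC(=O)CP(=O)(OCC)OCC | starting material
3 | ethyl (2E)-4-methylpenta-2,4-dienoate | C=C(C)/C=C/C(=O)OCC | intermediate
4 | (2E)-4-methylpenta-2,4-dien-1-ol | C=C(C)/C=C/CO | intermediate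
5 | 1-methoxy-4-({[(2E)-4-methylpenta-2,4-dien-1-yl]oxy}methyl)benzene | C=C(C)/C=C/COCc1ccc(OC)cc1 | intermediate
6 | (R)-lactic acid | C[C@@H](O)C(=O)O | starting material
7 | pivalaldehyde (2,2-dimethylpropanal) | CC(C)(C)C=O | starting material
8 | (2R,5R)-2-tert-butyl-5-methyl-1,3-dioxolan-4-one (cis) | C[C@H]1O[C@@H](C(C)(C)C)OC1=O | intermediate
9 | (2S,5S)-5-bromo-2-tert-butyl-5-methyl-1,3-dioxolan-4-one (bromine trans to tert-butyl) | C[C@@]1(Br)O[C@@H](C(C)(C)C)OC1=O | intermediate (not isolated)
10 | (2R)-2-tert-butyl-5-methylidene-1,3-dioxolan-4-one | C=C1O[C@@H](C(C)(C)C)OC1=O | intermediate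
11 | (2R,5S,6S)-2-tert-butyl-6-{[(4-methoxyphenyl)methoxy]methyl}-8-methyl-1,3-dioxaspiro[4.5]dec-7-en-4-one (ring oxygen cis to the C6 arm) | CC1=C[C@@H](COCc3ccc(OC)cc3)[C@]2(CC1)O[C@@H](C(C)(C)C)OC2=O | intermediate
12 | (1S,2S)-1-(hydroxymethyl)-2-{[(4-methoxyphenyl)methoxy]methyl}-4-methylcyclohex-3-en-1-ol | CC1=C[C@@H](COCc2ccc(OC)cc2)[C@@](CO)(O)CC1 | intermediate
13 | [(1S,2S)-1-hydroxy-2-{[(4-methoxyphenyl)methoxy]methyl}-4-methylcyclohex-3-en-1-yl]methyl 4-methylbenzenesulfonate | CC1=C[C@@H](COCc2ccc(OC)cc2)[C@@](COS(=O)(=O)c2ccc(C)cc2)(O)CC1 | intermediate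
14 | (3S,4S)-4-{[(4-methoxyphenyl)methoxy]methyl}-6-methyl-1-oxaspiro[2.5]oct-5-ene | CC1=C[C@@H](COCc3ccc(OC)cc3)[C@]2(CO2)CC1 | intermediate (not isolated)
15 | (1S,2S)-2-{[(4-methoxyphenyl)methoxy]methyl}-1,4-dimethylcyclohex-3-en-1-ol (hydroxyl cis to the arm) | CC1=C[C@@H](COCc2ccc(OC)cc2)[C@@](C)(O)CC1 | intermediate
16 | triethyl{[(1S,2S)-2-{[(4-methoxyphenyl)methoxy]methyl}-1,4-dimethylcyclohex-3-en-1-yl]oxy}silane | CC1=C[C@@H](COCc2ccc(OC)cc2)[C@@](C)(O[Si](CC)(CC)CC)CC1 | intermediate
17 | (1S,2R,3R,4S)-3-{[(4-methoxyphenyl)methoxy]methyl}-1,4-dimethyl-4-[(triethylsilyl)oxy]cyclohexane-1,2-diol (cis diol, trans to the arm) | C[C@@]1(O)[C@H](O)[C@@H](COCc2ccc(OC)cc2)[C@@](C)(O[Si](CC)(CC)CC)CC1 | intermediate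
18 | (1R,2S,5S,6R)-2-hydroxy-6-{[(4-methoxyphenyl)methoxy]methyl}-2,5-dimethyl-5-[(triethylsilyl)oxy]cyclohexyl methanesulfonate | C[C@@]1(O)[C@H](OS(C)(=O)=O)[C@@H](COCc2ccc(OC)cc2)[C@@](C)(O[Si](CC)(CC)CC)CC1 | intermediate
19 | 1-[(1S,2S,3S)-2-{[(4-methoxyphenyl)methoxy]methyl}-3-methyl-3-[(triethylsilyl)oxy]cyclopentyl]ethan-1-one | CC(=O)[C@H]1CC[C@](C)(O[Si](CC)(CC)CC)[C@@H]1COCc1ccc(OC)cc1 | intermediate
20 | triethyl{[(1S,2S,3S)-2-{[(4-methoxyphenyl)methoxy]methyl}-1-methyl-3-(prop-1-en-2-yl)cyclopentyl]oxy}silane | C=C(C)[C@H]1CC[C@](C)(O[Si](CC)(CC)CC)[C@@H]1COCc1ccc(OC)cc1 | intermediate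
21 | [(1S,2S,5S)-2-methyl-5-(prop-1-en-2-yl)-2-[(triethylsilyl)oxy]cyclopentyl]methanol | C=C(C)[C@H]1CC[C@](C)(O[Si](CC)(CC)CC)[C@@H]1CO | intermediate
22 | (1R,2S,5S)-2-methyl-5-(prop-1-en-2-yl)-2-[(triethylsilyl)oxy]cyclopentane-1-carbaldehyde | C=C(C)[C@H]1CC[C@](C)(O[Si](CC)(CC)CC)[C@@H]1C=O | intermediate
23 | ethyl (2E)-4-(diethoxyphosphoryl)-3-methylbut-2-enoate | CCOC(=O)/C=C(\C)CP(=O)(OCC)OCC | starting material
24 | ethyl (2E,4E)-3-methyl-5-[(1R,2S,5S)-2-methyl-5-(prop-1-en-2-yl)-2-[(triethylsilyl)oxy]cyclopentyl]penta-2,4-dienoate | C=C(C)[C@H]1CC[C@](C)(O[Si](CC)(CC)CC)[C@@H]1/C=C/C(C)=C/C(=O)OCC | intermediate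
25 | (2E,4E)-3-methyl-5-[(1R,2S,5S)-2-methyl-5-(prop-1-en-2-yl)-2-[(triethylsilyl)oxy]cyclopentyl]penta-2,4-dien-1-ol | C=C(C)[C@H]1CC[C@](C)(O[Si](CC)(CC)CC)[C@@H]1/C=C/C(C)=C/CO | intermediate
26 | {[(1S,2R,3S)-2-[(1E,3E)-5-bromo-3-methylpenta-1,3-dien-1-yl]-1-methyl-3-(prop-1-en-2-yl)cyclopentyl]oxy}triethylsilane | C=C(C)[C@H]1CC[C@](C)(O[Si](CC)(CC)CC)[C@@H]1/C=C/C(C)=C/CBr | intermediate (not isolated)
27 | triphenyl{(2E,4E)-3-methyl-5-[(1R,2S,5S)-2-methyl-5-(prop-1-en-2-yl)-2-[(triethylsilyl)oxy]cyclopentyl]penta-2,4-dien-1-yl}phosphonium bromide | C=C(C)[C@H]1CC[C@](C)(O[Si](CC)(CC)CC)[C@@H]1/C=C/C(C)=C/C[P+](c1ccccc1)(c1ccccc1)c1ccccc1.[Br-] | intermediate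
28 | pseudoionone, (3E,5E)-6,10-dimethylundeca-3,5,9-trien-2-one | CC(C)=CCC/C(C)=C/C=C/C(C)=O | starting material
29 | (4E,6E)-3,7,11-trimethyldodeca-1,4,6,10-tetraen-3-ol (racemic) | CC(C)=CCC/C(C)=C/C=C/C(C)(O)C=C | intermediate
30 | triphenyl[(2E,4E,6E)-3,7,11-trimethyldodeca-2,4,6,10-tetraen-1-yl]phosphonium bromide | CC(C)=CCC/C(C)=C/C=C/C(C)=C/C[P+](c1ccccc1)(c1ccccc1)c1ccccc1.[Br-] | intermediate
31 | (2E,4E,6E)-2,7-dimethylocta-2,4,6-trienedial | O=C/C(C)=C/C=C/C=C(\C)C=O | starting material
32 | (2E,4E,6E,8E,10E,12E,14E)-2,7,11,15,19-pentamethylicosa-2,4,6,8,10,12,14,18-octaenal | O=C/C(C)=C/C=C/C=C(C)/C=C/C=C(C)/C=C/C=C(\C)CCC=C(C)C | intermediate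
33 | triethyl({(1S,2R,3S)-1-methyl-2-[(all-E)-3,7,12,16,20,24-hexamethylpentacosa-1,3,5,7,9,11,13,15,17,19,23-undecaen-1-yl]-3-(prop-1-en-2-yl)cyclopentyl}oxy)silane | C=C(C)[C@H]1CC[C@](C)(O[Si](CC)(CC)CC)[C@@H]1/C=C/C(C)=C/C=C/C(C)=C/C=C/C=C(C)/C=C/C=C(C)/C=C/C=C(\C)CCC=C(C)C | intermediate
34 | (1S,2R,3S)-1-methyl-2-[(all-E)-3,7,12,16,20,24-hexamethylpentacosa-1,3,5,7,9,11,13,15,17,19,23-undecaen-1-yl]-3-(prop-1-en-2-yl)cyclopentan-1-ol; carotenoid numbering (2S,5S,6R) | C=C(C)[C@H]1CC[C@](C)(O)[C@@H]1/C=C/C(C)=C/C=C/C(C)=C/C=C/C=C(C)/C=C/C=C(C)/C=C/C=C(\C)CCC=C(C)C | target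

## Step count and risks

Total step count: 24. Longest linear sequence: 19 steps (steps 1–3, 6–19, 23 and 24). Steps 4–5 and 20–22 are side branches.

**Step 13 (key step).** Two processes can starve the rearrangement.
- Osmylation in step 11 may occur partly on the face syn to the C6 arm. The resulting mesylate is axial in the stable chair, so methyl shift and elimination replace ring contraction.
- Migration to the hindered C2 may be slow. The tertiary alkoxide can then take up the sulfonyl group, or the product methyl ketone can self-condense under alkoxide.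

Fallback: set out from alkene 16 and trigger the same C3 shift oxidatively. Thallium trinitrate, Tl(NO3)3·3H2O, in buffered methanol adds the metal to C2 and methanol to C1. Loss of the metal from C2 is accompanied by migration of C3 (oxidative ring contraction of a 1-methylcyclohexene, a known reaction type). The product is triethyl{[(1S,2S,3S)-3-(1,1-dimethoxyethyl)-2-{[(4-methoxyphenyl)methoxy]methyl}-1-methylcyclopentyl]oxy}silane F1. Hydrolysis on wet silica gel gives the ketone, and any C2 epimer is equilibrated to the trans isomer with K2CO3 in methanol. The route is rejoined at 19, and steps 11–13 are bypassed.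

**Step 6.** The cycloaddition may show insufficient preference for the carbonyl-exo mode, which would put the C5 oxygen trans to the arm. It may also be slow, so that the dienophile polymerises. Fallback: set out from diene 5 and use a catalytic enantioselective Diels–Alder reaction with 2-bromoacrolein, under a chiral B-aryl oxazaborolidinium triflimide made from the α,α-diphenylprolinol enantiomer that exposes the required dienophile face.
- α-Substituted acroleins react with the formyl group exo, so bromine ends up cis to the arm in (1S,2S)-1-bromo-2-{[(4-methoxyphenyl)methoxy]methyl}-4-methylcyclohex-3-ene-1-carbaldehyde F2.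
- NaBH4 should give [(1S,2S)-1-bromo-2-{[(4-methoxyphenyl)methoxy]methyl}-4-methylcyclohex-3-en-1-yl]methanol F3.
- K2CO3 in methanol should close (3R,4S)-4-{[(4-methoxyphenyl)methoxy]methyl}-6-methyl-1-oxaspiro[2.5]oct-5-ene F4, with inversion at C5.
- Dilute HClO4 in aqueous THF should open the epoxide at the tertiary carbon with a second inversion, which places the C5 hydroxyl cis to the arm.

The route is rejoined at diol 12.

**Step 17.** The basic phosphonate anion may deprotonate aldehyde 22 at C6, leading to epimerisation or loss of the β-silyloxy group. Geometric purity at C9=C10 may also erode. Fallback: set out from 22 and use the neutral stabilised ylide 1-(triphenylphosphoranylidene)propan-2-one in toluene at 80 °C. This should give (3E)-4-[(1R,2S,5S)-2-methyl-5-(prop-1-en-2-yl)-2-[(triethylsilyl)oxy]cyclopentyl]but-3-en-2-one F5 without any strong base meeting the aldehyde. Horner–Wadsworth–Emmons reaction of this methyl ketone with 2 (NaH, THF), followed by separation of the 9Z isomer, rejoins the route at 24.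

**Step 23.** The Wittig coupling may give poor E selectivity at C11=C12, and polyene may be lost during the thermal equilibration. Fallback: set out from alcohol 25 and make bromide 26 as in the first stage of step 19. Arbuzov reaction with triethyl phosphite should give diethyl {(2E,4E)-3-methyl-5-[(1R,2S,5S)-2-methyl-5-(prop-1-en-2-yl)-2-[(triethylsilyl)oxy]cyclopentyl]penta-2,4-dien-1-yl}phosphonate F6. Its Horner–Wadsworth–Emmons reaction with 32 (KOt-Bu, THF, −30 °C) forms C11=C12 mainly as the E isomer and rejoins the route at 33.

## Further compounds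

F1 | step 13 | triethyl{[(1S,2S,3S)-3-(1,1-dimethoxyethyl)-2-{[(4-methoxyphenyl)methoxy]methyl}-1-methylcyclopentyl]oxy}silane | COC(C)(OC)[C@H]1CC[C@](C)(O[Si](CC)(CC)CC)[C@@H]1COCc1ccc(OC)cc1
F2 | step 6 | (1S,2S)-1-bromo-2-{[(4-methoxyphenyl)methoxy]methyl}-4-methylcyclohex-3-ene-1-carbaldehyde | CC1=C[C@@H](COCc2ccc(OC)cc2)[C@@](C=O)(Br)CC1
F3 | step 6 | [(1S,2S)-1-bromo-2-{[(4-methoxyphenyl)methoxy]methyl}-4-methylcyclohex-3-en-1-yl]methanol | CC1=C[C@@H](COCc2ccc(OC)cc2)[C@@](CO)(Br)CC1
F4 | step 6 | (3R,4S)-4-{[(4-methoxyphenyl)methoxy]methyl}-6-methyl-1-oxaspiro[2.5]oct-5-ene | CC1=C[C@@H](COCc3ccc(OC)cc3)[C@]2(OC2)CC1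
F5 | step 17 | (3E)-4-[(1R,2S,5S)-2-methyl-5-(prop-1-en-2-yl)-2-[(triethylsilyl)oxy]cyclopentyl]but-3-en-2-one | C=C(C)[C@H]1CC[C@](C)(O[Si](CC)(CC)CC)[C@@H]1/C=C/C(C)=O
F6 | step 23 | diethyl {(2E,4E)-3-methyl-5-[(1R,2S,5S)-2-methyl-5-(prop-1-en-2-yl)-2-[(triethylsilyl)oxy]cyclopentyl]penta-2,4-dien-1-yl}phosphonate | C=C(C)[C@H]1CC[C@](C)(O[Si](CC)(CC)CC)[C@@H]1/C=C/C(C)=C/CP(=O)(OCC)OCC
A1 | alternative 1 | cyclopent-2-en-1-one | O=C1C=CCC1
A2 | alternative 1 | (2S,3S)-2-(dimethoxymethyl)-3-(prop-1-en-2-yl)cyclopentan-1-one | C=C(C)[C@H]1CCC(=O)[C@@H]1C(OC)OC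
A3 | alternative 2 | (S)-limonene | CC1=CC[C@H](CC1)C(C)=C
A4 | alternative 2 | (3S)-6-oxo-3-(prop-1-en-2-yl)heptanoic acid | C=C(C)[C@H](CC(=O)O)CCC(C)=O
A5 | alternative 2 | (1R,2S,5S)-5-methyl-2-(prop-1-en-2-yl)-6-oxabicyclo[3.2.0]heptan-7-one | C=C(C)[C@H]1CC[C@]2(C)OC(=O)[C@H]12
A6 | alternative 3 | tert-butyl{[(3S,1E,6E)-1-methoxy-3,7-dimethyl-8-(trimethylsilyl)octa-1,6-dien-3-yl]oxy}dimethylsilane | CO/C=C/[C@@](C)(O[Si](C)(C)C(C)(C)C)CC/C=C(\C)C[Si](C)(C)C
A7 | alternative 3 | tert-butyl{[(1S,2R,3S)-2-(dimethoxymethyl)-1-methyl-3-(prop-1-en-2-yl)cyclopentyl]oxy}dimethylsilane | C=C(C)[C@H]1CC[C@](C)(O[Si](C)(C)C(C)(C)C)[C@@H]1C(OC)OC
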